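**Plan**
1. Retrosynthesis: open the epoxide (C4–O–C5) to a C5 mesylate and C4 alcohol, return the exocyclic methylene to a C13 allylic carbonate (C7–H), then cut C5–C6 of the ten-membered ring, then the C8/C9 esters, C1=C10, C9–C10 and C7–C8.
2. Forward: the chain is joined at C7–C8 (furyllithium acylation), C9–C10 (phosphonate alkylation) and C1=C10 (Horner–Wadsworth–Emmons); C9 and C8 are then oxygenated, the silylfuran is oxidised to the butenolide, the carbocycle closes last at C5–C6, and the epoxide is made at the end.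
3. Feature used: the γ-lactone O–C12(=O)–C11–C7–C6 is the keto form of a 2-oxyfuran whose free α-carbon C6 is bonded to the oxygen-bearing C5 (later an epoxide carbon), which is a vinylogous aldol retron.
4. Stereochemistry: C4 from (R)-linalool; C9 by reagent-controlled enolate hydroxylation; C8 by Felkin–Anh reduction next to C9; C5 and C6 in the aldol macrocyclisation; C7 by hydride delivery from palladium; C5 inverted on epoxide closure; the 1(10) geometry from the olefination.

Key step: step 18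

Assumption: locants follow the germacrane numbering of the target (C1–C15; C12 lactone carbonyl, C13 exocyclic carbon, C14 ester carbon); Ar1 = 5-(tert-butyldimethylsilyl)-4-{[(tert-butyldiphenylsilyl)oxy]methyl}furan-3-yl, Bt = 4-{[(tert-butyldiphenylsilyl)oxy]methyl}-5-oxo-2,5-dihydrofuran-3-yl, Ar2 = 4-{[(tert-butyldiphenylsilyl)oxy]methyl}-5-[(triisopropylsilyl)oxy]furan-3-yl; (R)-linalool of high enantiomeric purity is taken as commercial.

Step 1
Reactants: 1 (R)-(−)-linalool
Product: 3 (2R)-2-methylpentane-1,2,5-triol, via dialdehyde equivalent 2 (not isolated)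
Conditions: O3, CH2Cl2/MeOH, −78 °C; then NaBH4, −78 °C → rt
Reagents that add atoms: ozone, [O-][O+]=O
Why: Exhaustive ozonolysis cleaves both alkenes and borohydride reduction of the ozonides gives the two primary alcohols (C1 and C5), while the tertiary carbinol C4 is untouched and keeps the (R) configuration of linalool.

Step 2
Reactants: 3 (2R)-2-methylpentane-1,2,5-triol
Product: 4 3-[(4R)-2,2,4-trimethyl-1,3-dioxolan-4-yl]propan-1-ol
Conditions: Me2C(OMe)2, PPTS (cat.), acetone, rt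
Reagents that add atoms: 2,2-dimethoxypropane, COC(C)(C)OC
Why: Acid-catalysed transketalisation under thermodynamic control prefers the five-membered dioxolane of the C4/C5 1,2-diol and leaves the C1 hydroxyl free.

Step 3
Reactants: 4 3-[(4R)-2,2,4-trimethyl-1,3-dioxolan-4-yl]propan-1-ol
Product: 5 3-[(4R)-2,2,4-trimethyl-1,3-dioxolan-4-yl]propanal
Conditions: TEMPO (cat.), PhI(OAc)2, CH2Cl2, rt
Reagents that add atoms: none
Why: Oxoammonium (TEMPO) oxidation of the primary alcohol stops at the aldehyde under neutral conditions that leave the acetonide intact.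

Step 4
Reactants: 6 furan-3-ylmethanol
Product: 7 tert-butyl(furan-3-ylmethoxy)dimethylsilane
Conditions: TBSCl, imidazole, DMF, rt
Reagents that add atoms: tert-butyldimethylsilyl chloride, CC(C)(C)[Si](C)(C)Cl
Why: Imidazole-promoted silylation of the primary alcohol prepares the silicon transfer of the next step.

Step 5
Reactants: 7 tert-butyl(furan-3-ylmethoxy)dimethylsilane
Product: 8 [2-(tert-butyldimethylsilyl)furan-3-yl]methanol
Conditions: n-BuLi, HMPA, THF, −78 °C → rt
Reagents that add atoms: none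
Why: Lithiation at the furan carbon next to the silyloxymethyl group is followed by a [1,4] O→C silyl shift (retro-Brook rearrangement), which places silicon regiospecifically on the future carbonyl carbon C12 and blocks it.

Step 6
Reactants: 8 [2-(tert-butyldimethylsilyl)furan-3-yl]methanol; 9 2-chloro-N-methoxy-N-methylacetamide
Product: 11 1-[5-(tert-butyldimethylsilyl)-4-(hydroxymethyl)furan-3-yl]-2-chloroethan-1-one, via dilithio furan 10 (not isolated)
Conditions: n-BuLi (2.2 equiv), DME, 0 °C; then 9, −78 °C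
Reagents that add atoms: none
Why: With C12 blocked, alkoxide-directed ortho-lithiation occurs at the future C7, and Weinreb amide acylation through a chelated tetrahedral adduct delivers the α-chloro ketone (C8, C9) without over-addition.

Step 7
Reactants: 11 1-[5-(tert-butyldimethylsilyl)-4-(hydroxymethyl)furan-3-yl]-2-chloroethan-1-one
Product: 12 1-Ar1-2-chloroethan-1-one
Conditions: TBDPSCl, Et3N, DMAP (cat.), CH2Cl2, 0 °C → rt
Reagents that add atoms: tert-butyldiphenylsilyl chloride, CC(C)(C)[Si](Cl)(c1ccccc1)c1ccccc1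
Why: Silylation of the primary C13 alcohol with an acid-stable silyl group that survives steps 13–18, using a weakly nucleophilic amine so the chloro ketone is not alkylated.

Step 8
Reactants: 13 trimethyl phosphonoacetate; 12 1-Ar1-2-chloroethan-1-one
Product: 15 methyl 2-(dimethoxyphosphoryl)-4-oxo-4-Ar1-butanoate, via sodium phosphonate enolate 14 (not isolated)
Conditions: NaH, THF, 0 °C; then 12, NaI (cat.), rt
Reagents that add atoms: none
Why: SN2 C-alkylation of the stabilised phosphonate carbanion by the activated α-halo ketone (iodide-assisted) forms the C9–C10 bond.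

Step 9
Reactants: 15 methyl 2-(dimethoxyphosphoryl)-4-oxo-4-Ar1-butanoate; 5 3-[(4R)-2,2,4-trimethyl-1,3-dioxolan-4-yl]propanal
Product: 16 methyl (2E)-2-(2-oxo-2-Ar1-ethyl)-5-[(4R)-2,2,4-trimethyl-1,3-dioxolan-4-yl]pent-2-enoate
Conditions: LiCl, DBU, MeCN, 0 °C → rt
Reagents that add atoms: none
Why: Horner–Wadsworth–Emmons olefination under Masamune–Roush conditions with an α-substituted phosphonoacetate places C2 trans to the ester (1(10)E, as in the target), and the mild base limits deconjugation of the product.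

Step 10
Reactants: 16 methyl (2E)-2-(2-oxo-2-Ar1-ethyl)-5-[(4R)-2,2,4-trimethyl-1,3-dioxolan-4-yl]pent-2-enoate
Product: 19 methyl (2E)-2-[(1R)-1-acetoxy-2-oxo-2-Ar1-ethyl]-5-[(4R)-2,2,4-trimethyl-1,3-dioxolan-4-yl]pent-2-enoate, via sodium dienolate 17 (not isolated), via sodium alkoxide 18 (not isolated)
Conditions: NaN(SiMe3)2, THF, −78 °C; (−)-(camphorsulfonyl)oxaziridine, −78 °C; then Ac2O, −78 → −20 °C
Reagents that add atoms: (−)-(camphorsulfonyl)oxaziridine, CC1(C)[C@H]2CC[C@@]13CS(=O)(=O)N4O[C@@]34C2; acetic anhydride, CC(=O)OC(C)=O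
Why: Asymmetric enolate hydroxylation with a chiral N-sulfonyloxaziridine oxidises the (Z)-enolate at its α-carbon C9, the camphor skeleton selecting the enolate face (the (−)-reagent should give 9R by analogy with aryl benzyl ketone enolates), and in-flask acetylation avoids handling the base-sensitive α-hydroxy ketone.

Step 11
Reactants: 19 methyl (2E)-2-[(1R)-1-acetoxy-2-oxo-2-Ar1-ethyl]-5-[(4R)-2,2,4-trimethyl-1,3-dioxolan-4-yl]pent-2-enoate
Product: 20 methyl (2E)-2-[(1R,2R)-1-acetoxy-2-hydroxy-2-Ar1-ethyl]-5-[(4R)-2,2,4-trimethyl-1,3-dioxolan-4-yl]pent-2-enoate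
Conditions: LiBH(s-Bu)3, THF, −78 °C; then AcOH, −78 °C
Reagents that add atoms: none
Why: Felkin–Anh-controlled reduction with a bulky, non-chelating borohydride, the C9 acetoxy group lying anti to the incoming hydride, should give the 8,9-syn alcohol (8R), and the aryl ketone reacts at −78 °C faster than the esters or the hindered enoate.

Step 12
Reactants: 20 methyl (2E)-2-[(1R,2R)-1-acetoxy-2-hydroxy-2-Ar1-ethyl]-5-[(4R)-2,2,4-trimethyl-1,3-dioxolan-4-yl]pent-2-enoate
Product: 21 methyl (2E)-2-[(1R,2R)-1-acetoxy-2-(methacryloyloxy)-2-Ar1-ethyl]-5-[(4R)-2,2,4-trimethyl-1,3-dioxolan-4-yl]pent-2-enoate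
Conditions: methacryloyl chloride, Et3N, DMAP (cat.), CH2Cl2, 0 °C
Reagents that add atoms: methacryloyl chloride, C=C(C)C(Cl)=O
Why: DMAP-catalysed acylation through the acylpyridinium ion is fast enough to outrun 1,2-acetyl migration and lactonisation of the C8 alcohol onto the C14 ester.

Step 13
Reactants: 21 methyl (2E)-2-[(1R,2R)-1-acetoxy-2-(methacryloyloxy)-2-Ar1-ethyl]-5-[(4R)-2,2,4-trimethyl-1,3-dioxolan-4-yl]pent-2-enoate
Product: 22 methyl (2E)-2-[(1R,2R)-1-acetoxy-2-(methacryloyloxy)-2-Bt-ethyl]-5-[(4R)-2,2,4-trimethyl-1,3-dioxolan-4-yl]pent-2-enoate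
Conditions: AcOOH, NaOAc, CH2Cl2, 0 °C → rt
Reagents that add atoms: peracetic acid, CC(=O)OO
Why: Peracid ipso-oxidation of a 2-silylfuran (attack at the silicon-bearing carbon, C→O silyl shift, protonation at C6) gives the 2(5H)-furanone with its carbonyl at C12 only, and the electron-poor alkenes are inert to the buffered peracid.

Step 14
Reactants: 22 methyl (2E)-2-[(1R,2R)-1-acetoxy-2-(methacryloyloxy)-2-Bt-ethyl]-5-[(4R)-2,2,4-trimethyl-1,3-dioxolan-4-yl]pent-2-enoate
Product: 23 methyl (2E,6R)-2-[(1R,2R)-1-acetoxy-2-(methacryloyloxy)-2-Bt-ethyl]-6,7-dihydroxy-6-methylhept-2-enoate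
Conditions: AcOH/H2O/THF (3:1:1), 40 °C
Reagents that add atoms: none
Why: Acid hydrolysis of the terminal acetonide; the tert-butyldiphenylsilyl ether, the esters and the butenolide are stable to aqueous acetic acid.

Step 15
Reactants: 23 methyl (2E,6R)-2-[(1R,2R)-1-acetoxy-2-(methacryloyloxy)-2-Bt-ethyl]-6,7-dihydroxy-6-methylhept-2-enoate
Product: 24 methyl (2E,6R)-2-[(1R,2R)-1-acetoxy-2-(methacryloyloxy)-2-Bt-ethyl]-6-hydroxy-6-methyl-7-oxohept-2-enoate
Conditions: SO3·pyridine, DMSO, i-Pr2NEt, CH2Cl2, 0 °C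
Reagents that add atoms: none
Why: Parikh–Doering oxidation converts the primary alcohol into the C5 aldehyde and cannot touch the tertiary alcohol; the aldehyde has no α-hydrogen, so C4 cannot epimerise.

Step 16
Reactants: 24 methyl (2E,6R)-2-[(1R,2R)-1-acetoxy-2-(methacryloyloxy)-2-Bt-ethyl]-6-hydroxy-6-methyl-7-oxohept-2-enoate
Product: 25 methyl (2E,6R)-2-[(1R,2R)-1-acetoxy-2-(methacryloyloxy)-2-Bt-ethyl]-6-methyl-7-oxo-6-[(triethylsilyl)oxy]hept-2-enoate
Conditions: TESOTf, 2,6-lutidine, CH2Cl2, −78 °C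
Reagents that add atoms: triethylsilyl trifluoromethanesulfonate, CC[Si](CC)(CC)OS(=O)(=O)C(F)(F)F
Why: Silyl triflate silylation of the hindered tertiary alcohol gives the non-chelating C4 silyl ether needed for Felkin–Anh control in step 18.

Step 17
Reactants: 25 methyl (2E,6R)-2-[(1R,2R)-1-acetoxy-2-(methacryloyloxy)-2-Bt-ethyl]-6-methyl-7-oxo-6-[(triethylsilyl)oxy]hept-2-enoate
Product: 26 methyl (2E,6R)-2-[(1R,2R)-1-acetoxy-2-(methacryloyloxy)-2-Ar2-ethyl]-6-methyl-7-oxo-6-[(triethylsilyl)oxy]hept-2-enoate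
Conditions: TIPSOTf, Et3N, CH2Cl2, 0 °C
Reagents that add atoms: triisopropylsilyl trifluoromethanesulfonate, CC(C)[Si](OS(=O)(=O)C(F)(F)F)(C(C)C)C(C)C
Why: Soft enolisation (O-silylation of the lactone carbonyl, then γ-deprotonation at C6 by the amine) gives the aromatic 2-silyloxyfuran, while the aldehyde cannot enolise and the excess amine keeps the medium non-acidic.

Step 18
Reactants: 26 methyl (2E,6R)-2-[(1R,2R)-1-acetoxy-2-(methacryloyloxy)-2-Ar2-ethyl]-6-methyl-7-oxo-6-[(triethylsilyl)oxy]hept-2-enoate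
Product: 27 methyl (1(10)E,4R,5S,6S,8R,9R)-9-acetoxy-13-[(tert-butyldiphenylsilyl)oxy]-5-hydroxy-8-(methacryloyloxy)-4-[(triethylsilyl)oxy]germacra-1(10),7(11)-dien-12,6-olid-14-oate
Conditions: BF3·OEt2, CH2Cl2 (about 1 mM), −78 °C, slow addition of 26
Reagents that add atoms: none
Why: Proposed new method: BF3 activates the non-enolisable C5 aldehyde and the 2-silyloxyfuran attacks through C6, its only free nucleophilic carbon (C11 is fully substituted), in an open transition state; loss of the silyl group as its fluoride turns the furan into the C7=C11 butenolide. The closest known reaction is the intermolecular vinylogous Mukaiyama aldol addition of 2-silyloxyfurans to α-alkoxy aldehydes, which has not been used to close a ten-membered carbocycle. The ring closes in a 10-exo-trig mode by C5–C6 bond formation under high dilution. C5 is controlled by Felkin–Anh addition anti to the C4 silyloxy group under non-chelating BF3 activation; C6 is controlled by the tether, since the chain from C7 to C3 with its C8/C9 stereocentres lets only one furan face reach the aldehyde, which is expected to place the C5 hydroxyl and the C6 oxygen cis on the new ring. The step needs γ-selectivity, ring closure in preference to intermolecular aldol addition, and survival of the C8 ester and the C13 oxygen; these are secured by the furan substitution pattern, by dilution, and by working at −78 °C with a silyl ether in place of an acyloxy leaving group at C13.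

Step 19
Reactants: 27 methyl (1(10)E,4R,5S,6S,8R,9R)-9-acetoxy-13-[(tert-butyldiphenylsilyl)oxy]-5-hydroxy-8-(methacryloyloxy)-4-[(triethylsilyl)oxy]germacra-1(10),7(11)-dien-12,6-olid-14-oate
Product: 28 methyl (1(10)E,4R,5S,6S,8R,9R)-9-acetoxy-4,5,13-trihydroxy-8-(methacryloyloxy)germacra-1(10),7(11)-dien-12,6-olid-14-oate
Conditions: HF·pyridine, pyridine, THF, 0 °C → rt
Reagents that add atoms: none
Why: Fluoride-mediated Si–O cleavage removes both silyl ethers under mildly acidic conditions that should not trigger retro-aldol cleavage or elimination of the β-hydroxy butenolide.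

Step 20
Reactants: 28 methyl (1(10)E,4R,5S,6S,8R,9R)-9-acetoxy-4,5,13-trihydroxy-8-(methacryloyloxy)germacra-1(10),7(11)-dien-12,6-olid-14-oate
Product: 29 methyl (1(10)E,4R,5S,6S,8R,9R)-9-acetoxy-4,5-dihydroxy-8-(methacryloyloxy)-13-[(methoxycarbonyl)oxy]germacra-1(10),7(11)-dien-12,6-olid-14-oate
Conditions: ClCO2Me, pyridine, CH2Cl2, −20 °C
Reagents that add atoms: methyl chloroformate, COC(=O)Cl
Why: Chemoselective acylation, the unhindered primary allylic alcohol reacting with the chloroformate far faster than the neopentyl-type secondary and the tertiary alcohols.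

Step 21
Reactants: 29 methyl (1(10)E,4R,5S,6S,8R,9R)-9-acetoxy-4,5-dihydroxy-8-(methacryloyloxy)-13-[(methoxycarbonyl)oxy]germacra-1(10),7(11)-dien-12,6-olid-14-oate
Product: 30 methyl (1(10)E,4R,5S,6S,7R,8R,9R)-9-acetoxy-4,5-dihydroxy-8-(methacryloyloxy)germacra-1(10),11(13)-dien-12,6-olid-14-oate
Conditions: Pd2(dba)3·CHCl3 (cat.), n-Bu3P, HCO2NH4, THF, rt
Reagents that add atoms: none
Why: Tsuji-type palladium-catalysed formate hydrogenolysis with allylic transposition: zerovalent palladium ionises the primary allylic carbonate (much faster than the acetate or methacrylate), and within the allylpalladium formate the hydride goes to the more substituted terminus C7 from the face opposite the C5 substituent, cis to H6, giving the exocyclic methylene and the (7R) centre.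

Step 22
Reactants: 30 methyl (1(10)E,4R,5S,6S,7R,8R,9R)-9-acetoxy-4,5-dihydroxy-8-(methacryloyloxy)germacra-1(10),11(13)-dien-12,6-olid-14-oate
Product: 32 target, via C5 mesylate 31 (not isolated)
Conditions: MsCl, Et3N, CH2Cl2, −20 °C; then DBU, 0 °C → rt
Reagents that add atoms: none
Why: Sulfene mesylation selects the secondary C5 hydroxyl over the tertiary one, and the amidine base then triggers intramolecular Williamson displacement (3-exo-tet) by the C4 oxygen with inversion at C5, giving the trans-epoxide (5R) of the target.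

**Compound list**
1 | (R)-(−)-linalool, (3R)-3,7-dimethylocta-1,6-dien-3-ol | C=C[C@](C)(O)CCC=C(C)C | starting material
2 | (2R)-2-hydroxy-2-methylpentanedial, present as its ozonide and methoxy hydroperoxide forms | O=C[C@](C)(O)CCC=O | intermediate (not isolated)
3 | (2R)-2-methylpentane-1,2,5-triol | OC[C@](C)(O)CCCO | intermediate
4 | 3-[(4R)-2,2,4-trimethyl-1,3-dioxolan-4-yl]propan-1-ol | OCCC[C@]1(C)COC(C)(C)O1 | intermediate
5 | 3-[(4R)-2,2,4-trimethyl-1,3-dioxolan-4-yl]propanal | O=CCC[C@]1(C)COC(C)(C)O1 | intermediate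
6 | furan-3-ylmethanol | OCc1ccoc1 | starting material
7 | tert-butyl(furan-3-ylmethoxy)dimethylsilane | CC(C)(C)[Si](C)(C)OCc1ccoc1 | intermediate
8 | [2-(tert-butyldimethylsilyl)furan-3-yl]methanol | OCc1ccoc1[Si](C)(C)C(C)(C)C | intermediate
9 | 2-chloro-N-methoxy-N-methylacetamide | CON(C)C(=O)CCl | starting material
10 | lithium [2-(tert-butyldimethylsilyl)-4-lithiofuran-3-yl]methanolate | [Li]OCc1c([Li])coc1[Si](C)(C)C(C)(C)C | intermediate (not isolated)
11 | 1-[5-(tert-butyldimethylsilyl)-4-(hydroxymethyl)furan-3-yl]-2-chloroethan-1-one | OCc1c(C(=O)CCl)coc1[Si](C)(C)C(C)(C)C | intermediate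
12 | 1-[5-(tert-butyldimethylsilyl)-4-{[(tert-butyldiphenylsilyl)oxy]methyl}furan-3-yl]-2-chloroethan-1-one | CC(C)(C)[Si](OCc1c(C(=O)CCl)coc1[Si](C)(C)C(C)(C)C)(c1ccccc1)c1ccccc1 | intermediate
13 | trimethyl phosphonoacetate | COC(=O)CP(=O)(OC)OC | starting material
14 | sodium enolate of trimethyl phosphonoacetate | [Na+].COC(=O)[CH-]P(=O)(OC)OC | intermediate (not isolated)
15 | methyl 2-(dimethoxyphosphoryl)-4-oxo-4-Ar1-butanoate (racemic at C10) | COC(=O)C(CC(=O)c1coc([Si](C)(C)C(C)(C)C)c1CO[Si](c1ccccc1)(c1ccccc1)C(C)(C)C)P(=O)(OC)OC | intermediate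
16 | methyl (2E)-2-(2-oxo-2-Ar1-ethyl)-5-[(4R)-2,2,4-trimethyl-1,3-dioxolan-4-yl]pent-2-enoate | CC1(C)OC[C@@](C)(CC/C=C(/C(=O)OC)CC(=O)c2coc([Si](C)(C)C(C)(C)C)c2CO[Si](c2ccccc2)(c2ccccc2)C(C)(C)C)O1 | intermediate
17 | sodium (Z)-enolate of 16 across C8–C9 | [Na+].CC1(C)OC[C@@](C)(CC/C=C(/C(=O)OC)\C=C(/[O-])c2coc([Si](C)(C)C(C)(C)C)c2CO[Si](c2ccccc2)(c2ccccc2)C(C)(C)C)O1 | intermediate (not isolated)
18 | sodium alkoxide of the (9R)-9-hydroxy derivative of 16 | [Na+].CC1(C)OC[C@@](C)(CC/C=C(/C(=O)OC)[C@@H]([O-])C(=O)c2coc([Si](C)(C)C(C)(C)C)c2CO[Si](c2ccccc2)(c2ccccc2)C(C)(C)C)O1 | intermediate (not isolated)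
19 | methyl (2E)-2-[(1R)-1-acetoxy-2-oxo-2-Ar1-ethyl]-5-[(4R)-2,2,4-trimethyl-1,3-dioxolan-4-yl]pent-2-enoate | CC1(C)OC[C@@](C)(CC/C=C(/C(=O)OC)[C@@H](OC(C)=O)C(=O)c2coc([Si](C)(C)C(C)(C)C)c2CO[Si](c2ccccc2)(c2ccccc2)C(C)(C)C)O1 | intermediate
20 | methyl (2E)-2-[(1R,2R)-1-acetoxy-2-hydroxy-2-Ar1-ethyl]-5-[(4R)-2,2,4-trimethyl-1,3-dioxolan-4-yl]pent-2-enoate | CC1(C)OC[C@@](C)(CC/C=C(/C(=O)OC)[C@@H](OC(C)=O)[C@H](O)c2coc([Si](C)(C)C(C)(C)C)c2CO[Si](c2ccccc2)(c2ccccc2)C(C)(C)C)O1 | intermediate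
21 | methyl (2E)-2-[(1R,2R)-1-acetoxy-2-(methacryloyloxy)-2-Ar1-ethyl]-5-[(4R)-2,2,4-trimethyl-1,3-dioxolan-4-yl]pent-2-enoate | CC1(C)OC[C@@](C)(CC/C=C(/C(=O)OC)[C@@H](OC(C)=O)[C@H](OC(=O)C(C)=C)c2coc([Si](C)(C)C(C)(C)C)c2CO[Si](c2ccccc2)(c2ccccc2)C(C)(C)C)O1 | intermediate
22 | methyl (2E)-2-[(1R,2R)-1-acetoxy-2-(methacryloyloxy)-2-Bt-ethyl]-5-[(4R)-2,2,4-trimethyl-1,3-dioxolan-4-yl]pent-2-enoate | CC1(C)OC[C@@](C)(CC/C=C(/C(=O)OC)[C@@H](OC(C)=O)[C@H](OC(=O)C(C)=C)C2=C(CO[Si](c3ccccc3)(c3ccccc3)C(C)(C)C)C(=O)OC2)O1 | intermediate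
23 | methyl (2E,6R)-2-[(1R,2R)-1-acetoxy-2-(methacryloyloxy)-2-Bt-ethyl]-6,7-dihydroxy-6-methylhept-2-enoate | OC[C@](C)(O)CC/C=C(/C(=O)OC)[C@@H](OC(C)=O)[C@H](OC(=O)C(C)=C)C1=C(CO[Si](c2ccccc2)(c2ccccc2)C(C)(C)C)C(=O)OC1 | intermediate
24 | methyl (2E,6R)-2-[(1R,2R)-1-acetoxy-2-(methacryloyloxy)-2-Bt-ethyl]-6-hydroxy-6-methyl-7-oxohept-2-enoate | O=C[C@](C)(O)CC/C=C(/C(=O)OC)[C@@H](OC(C)=O)[C@H](OC(=O)C(C)=C)C1=C(CO[Si](c2ccccc2)(c2ccccc2)C(C)(C)C)C(=O)OC1 | intermediate
25 | methyl (2E,6R)-2-[(1R,2R)-1-acetoxy-2-(methacryloyloxy)-2-Bt-ethyl]-6-methyl-7-oxo-6-[(triethylsilyl)oxy]hept-2-enoate | O=C[C@](C)(O[Si](CC)(CC)CC)CC/C=C(/C(=O)OC)[C@@H](OC(C)=O)[C@H](OC(=O)C(C)=C)C1=C(CO[Si](c2ccccc2)(c2ccccc2)C(C)(C)C)C(=O)OC1 | intermediate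
26 | methyl (2E,6R)-2-[(1R,2R)-1-acetoxy-2-(methacryloyloxy)-2-Ar2-ethyl]-6-methyl-7-oxo-6-[(triethylsilyl)oxy]hept-2-enoate (seco aldehyde with 2-silyloxyfuran) | O=C[C@](C)(O[Si](CC)(CC)CC)CC/C=C(/C(=O)OC)[C@@H](OC(C)=O)[C@H](OC(=O)C(C)=C)c1coc(O[Si](C(C)C)(C(C)C)C(C)C)c1CO[Si](c1ccccc1)(c1ccccc1)C(C)(C)C | intermediate
27 | methyl (1(10)E,4R,5S,6S,8R,9R)-9-acetoxy-13-[(tert-butyldiphenylsilyl)oxy]-5-hydroxy-8-(methacryloyloxy)-4-[(triethylsilyl)oxy]germacra-1(10),7(11)-dien-12,6-olid-14-oate | C=C(C)C(=O)O[C@@H]1C2=C(CO[Si](c3ccccc3)(c3ccccc3)C(C)(C)C)C(=O)O[C@@H]2[C@H](O)[C@](C)(O[Si](CC)(CC)CC)CC/C=C(/C(=O)OC)[C@H]1OC(C)=O | intermediate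
28 | methyl (1(10)E,4R,5S,6S,8R,9R)-9-acetoxy-4,5,13-trihydroxy-8-(methacryloyloxy)germacra-1(10),7(11)-dien-12,6-olid-14-oate | C=C(C)C(=O)O[C@@H]1C2=C(CO)C(=O)O[C@@H]2[C@H](O)[C@](C)(O)CC/C=C(/C(=O)OC)[C@H]1OC(C)=O | intermediate
29 | methyl (1(10)E,4R,5S,6S,8R,9R)-9-acetoxy-4,5-dihydroxy-8-(methacryloyloxy)-13-[(methoxycarbonyl)oxy]germacra-1(10),7(11)-dien-12,6-olid-14-oate | C=C(C)C(=O)O[C@@H]1C2=C(COC(=O)OC)C(=O)O[C@@H]2[C@H](O)[C@](C)(O)CC/C=C(/C(=O)OC)[C@H]1OC(C)=O | intermediate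
30 | methyl (1(10)E,4R,5S,6S,7R,8R,9R)-9-acetoxy-4,5-dihydroxy-8-(methacryloyloxy)germacra-1(10),11(13)-dien-12,6-olid-14-oate | C=C(C)C(=O)O[C@@H]1[C@@H]2C(=C)C(=O)O[C@@H]2[C@H](O)[C@](C)(O)CC/C=C(/C(=O)OC)[C@H]1OC(C)=O | intermediate
31 | 5-O-methanesulfonyl derivative of 30 | C=C(C)C(=O)O[C@@H]1[C@@H]2C(=C)C(=O)O[C@@H]2[C@H](OS(C)(=O)=O)[C@](C)(O)CC/C=C(/C(=O)OC)[C@H]1OC(C)=O | intermediate (not isolated)
32 | methyl (1(10)E,4R,5R,6S,7S,8R,9R)-9-acetoxy-4,5-epoxy-8-(methacryloyloxy)germacra-1(10),11(13)-dien-12,6-olid-14-oate | C=C(C)C(=O)O[C@@H]1[C@@H]2C(=C)C(=O)O[C@@H]2[C@H]2O[C@]2(C)CC/C=C(/C(=O)OC)[C@H]1OC(C)=O | target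

**Totals**
Total step count: 22. Longest linear sequence: 19 steps (6 → 32 through steps 4–22); the linalool branch (steps 1–3) joins at step 9.

**Steps most likely to fail**

1. Step 18. The ring closure may lose to intermolecular aldol addition (oligomers), the furan may reach the aldehyde from the wrong face at C6, or the C8 ester may ionise under the Lewis acid. Fallback from 21 back to 27, with the polarity at C6 reversed and the dearomatisation postponed: 21 would be iodinated at its free furan carbon C6 (N-iodosuccinimide, DMF, 0 °C) to give the iodofuran F1. Acetonide hydrolysis as in step 14 would give the diol F2, Parikh–Doering oxidation the hydroxy aldehyde F3, and silylation with TESOTf the silyl-protected aldehyde F4. An intramolecular Nozaki–Hiyama–Kishi reaction (CrCl2, NiCl2 cat., DMF/THF, high dilution), a known route to ten-membered carbocycles, would then close C5–C6 to the furan-fused carbinol F5, with C5 set by the same Felkin–Anh preference. Peracetic acid oxidation of the silylfuran as in step 13 would convert F5 into 27, C6 being set on protonation of the intermediate 2-oxyfuran at the acidic γ-position.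

2. Step 21. The hydride may be delivered to the CH2 terminus (giving the conjugated α-methyl butenolide) or to the wrong face of C7, or the C9 allylic acetate may ionise as well. Fallback from 28 back to 30 without palladium: a Mitsunobu reaction of the primary allylic alcohol of 28 with 2-nitrobenzenesulfonylhydrazide (PPh3, diethyl azodicarboxylate, THF, −30 °C) would give the N-allyl sulfonylhydrazine F6. On warming, F6 loses the sulfinic acid to give the allylic diazene F7, which expels dinitrogen in a retro-ene step that moves hydrogen to C7 and the double bond to C11=C13 (reductive 1,3-transposition of an allylic alcohol), arriving at 30.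

3. Step 13. The peracid may attack the free furan carbon C6 instead of the silicon-bearing carbon, or the bulky silyl group may slow the ipso-oxidation so that ring-opened ene-dione products form. Fallback from 21 back to 22: sensitised photooxygenation (O2, rose bengal, visible light, CH2Cl2/MeOH, −78 °C) of the 2-silylfuran, in which the silicon-bearing carbon becomes the lactone carbonyl, would give the 5-hydroxybutenolide F8. Reduction of this lactol with NaBH4 (MeOH, 0 °C) and acidification to relactonise would give 22.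

**Further compounds**
F1 | step 18 | C6-iodo derivative of 21 (iodine on the free furan carbon) | CC1(C)OC[C@@](C)(CC/C=C(/C(=O)OC)[C@@H](OC(C)=O)[C@H](OC(=O)C(C)=C)c2c(I)oc([Si](C)(C)C(C)(C)C)c2CO[Si](c2ccccc2)(c2ccccc2)C(C)(C)C)O1
F2 | step 18 | C4,C5-diol of the iodofuran | OC[C@](C)(O)CC/C=C(/C(=O)OC)[C@@H](OC(C)=O)[C@H](OC(=O)C(C)=C)c1c(I)oc([Si](C)(C)C(C)(C)C)c1CO[Si](c1ccccc1)(c1ccccc1)C(C)(C)C
F3 | step 18 | C4-hydroxy C5-aldehyde of the iodofuran | O=C[C@](C)(O)CC/C=C(/C(=O)OC)[C@@H](OC(C)=O)[C@H](OC(=O)C(C)=C)c1c(I)oc([Si](C)(C)C(C)(C)C)c1CO[Si](c1ccccc1)(c1ccccc1)C(C)(C)C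
F4 | step 18 | C4-triethylsilyloxy C5-aldehyde of the iodofuran | O=C[C@](C)(O[Si](CC)(CC)CC)CC/C=C(/C(=O)OC)[C@@H](OC(C)=O)[C@H](OC(=O)C(C)=C)c1c(I)oc([Si](C)(C)C(C)(C)C)c1CO[Si](c1ccccc1)(c1ccccc1)C(C)(C)C
F5 | step 18 | furan-fused ten-membered C5 carbinol (C5–C6 bond closed, furan still silylated at C12) | C=C(C)C(=O)O[C@@H]1c2c(CO[Si](c3ccccc3)(c3ccccc3)C(C)(C)C)c([Si](C)(C)C(C)(C)C)oc2[C@H](O)[C@](C)(O[Si](CC)(CC)CC)CC/C=C(/C(=O)OC)[C@H]1OC(C)=O
F6 | step 21 | C13 N-(2-nitrobenzenesulfonyl)hydrazine derived from 28 | C=C(C)C(=O)O[C@@H]1C2=C(CN(N)S(=O)(=O)c3ccccc3[N+](=O)[O-])C(=O)O[C@@H]2[C@H](O)[C@](C)(O)CC/C=C(/C(=O)OC)[C@H]1OC(C)=O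
F7 | step 21 | C13 allylic diazene | C=C(C)C(=O)O[C@@H]1C2=C(CN=N)C(=O)O[C@@H]2[C@H](O)[C@](C)(O)CC/C=C(/C(=O)OC)[C@H]1OC(C)=O
F8 | step 13 | 6-hydroxy derivative of 22 (5-hydroxybutenolide, either configuration at C6) | CC1(C)OC[C@@](C)(CC/C=C(/C(=O)OC)[C@@H](OC(C)=O)[C@H](OC(=O)C(C)=C)C2=C(CO[Si](c3ccccc3)(c3ccccc3)C(C)(C)C)C(=O)OC2O)O1
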